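## Retrosynthetic overview
1. The target comes from its phenol MOM ether. The last step only unmasks the OH.
2. Key disconnection: the allylic C–O bond at the stereocentre, split into tiglate oxygen and a 1-alkyl-2-aryl-allylpalladium. Forming this bond fixes both the branched regiochemistry and the (S) configuration.
3. The allylpalladium is generated in the same flask from an aryl iodide and 6-methylhepta-1,2,5-triene by carbopalladation.
4. The aryl iodide comes from ortho-metalation/iodination of a MOM ether, made from the phenol, made by Baeyer–Villiger oxidation of 2,4-dimethoxy-3-methylbenzaldehyde. The allene comes from Crabbé–Ma homologation of the enyne made from prenyl bromide and ethynylmagnesium bromide.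
5. No ring is formed. The only ring, the arene, is bought intact.

The sense of induction of the new catalyst cannot be predicted. I take as the ligand the enantiomer of MeO-MOP that is found to give the (S) ester. Both mirror images are commercial.

## Route

Step 1
Reactants: 1 2,4-dimethoxy-3-methylbenzaldehyde
Product: 3 2,4-dimethoxy-3-methylphenol, via aryl formate 2 (not isolated)
Conditions: mCPBA (1.3 equiv), CH2Cl2, 0 °C to rt; aq NaHCO3 wash, solvent switch; K2CO3 (0.1 equiv), MeOH, rt
Reagents that add atoms: mCPBA (3-chloroperoxybenzoic acid), O=C(OO)c1cccc(Cl)c1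
Why: In this Baeyer–Villiger (Dakin-type) oxidation the electron-rich dialkoxyaryl group migrates in preference to hydride to give formate 2, and base-catalysed methanolysis frees the phenol; no stereocentre is involved.

Step 2
Reactants: 3 2,4-dimethoxy-3-methylphenol
Product: 4 1,3-dimethoxy-4-(methoxymethoxy)-2-methylbenzene
Conditions: MOMCl (1.5 equiv), iPr2NEt (2 equiv), CH2Cl2, 0 °C to reflux
Reagents that add atoms: chloromethyl methyl ether (MOMCl), COCCl
Why: Williamson-type O-alkylation by the reactive α-chloro ether installs an acetal that masks the OH (which would otherwise close a dihydrobenzofuran in step 6) and directs the next metalation.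

Step 3
Reactants: 4 1,3-dimethoxy-4-(methoxymethoxy)-2-methylbenzene
Product: 6 1-iodo-3,5-dimethoxy-2-(methoxymethoxy)-4-methylbenzene, via aryllithium 5 (not isolated)
Conditions: n-BuLi (1.2 equiv), TMEDA (1.2 equiv), THF, −78 to 0 °C, 1 h; I2 (1.3 equiv), THF, −78 °C to rt
Reagents that add atoms: iodine, II
Why: In this directed ortho-metalation the chelating OMOM group outcompetes OMe as director and has only one free ortho position, so aryllithium 5 forms there and is trapped by iodine.

Step 4
Reactants: 7 prenyl bromide (1-bromo-3-methylbut-2-ene); 8 ethynylmagnesium bromide (0.5 M in THF)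
Product: 9 5-methylhex-4-en-1-yne
Conditions: CuBr·SMe2 (5 mol %), THF, 0 °C to rt; fractional distillation
Reagents that add atoms: none
Why: Copper-catalysed allyl–alkynyl cross-coupling (SN2 at the primary carbon of the prenyl halide) gives the skipped enyne, and the minor SN2' isomer is removed by distillation.

Step 5
Reactants: 9 5-methylhex-4-en-1-yne
Product: 11 6-methylhepta-1,2,5-triene, via propargylic amine 10 (not isolated)
Conditions: (CH2O)n (2.5 equiv), Cy2NH (1.8 equiv), CuI (0.5 equiv), dioxane, reflux, 2–3 h; distillation
Reagents that add atoms: paraformaldehyde (formaldehyde unit), C=O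
Why: In the Crabbé–Ma allene homologation a copper-mediated Mannich (A3) coupling gives amine 10, and a copper-assisted 1,5-hydride shift from a cyclohexyl C–H with loss of the imine delivers the terminal allene.

Step 6 (key step)
Reactants: 6 1-iodo-3,5-dimethoxy-2-(methoxymethoxy)-4-methylbenzene; 11 6-methylhepta-1,2,5-triene (1.5 equiv); 12 tiglic acid, (E)-2-methylbut-2-enoic acid (1.5 equiv)
Product: 14 (S)-2-[3,5-dimethoxy-2-(methoxymethoxy)-4-methylphenyl]-6-methylhepta-1,5-dien-3-yl (E)-2-methylbut-2-enoate, via allylpalladium tiglate 13 (not isolated)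
Conditions: Pd2(dba)3·CHCl3 (2.5 mol %), MeO-MOP [2-(diphenylphosphino)-2'-methoxy-1,1'-binaphthyl, 10 mol %] of the handedness that delivers the (S) ester, Ag2CO3 (0.75 equiv), 4 Å MS, toluene, dark, 35 °C; stop when 6 is consumed and filter through silica at once
Reagents that add atoms: none
Why: Proposed new method: this is an intermolecular, branched- and enantioselective 1,2-aryl-acyloxylation of a monosubstituted allene, in which oxidative addition of 6 to zerovalent palladium, removal of iodide as AgI and syn-carbopalladation of the terminal C=C of 11 (aryl to the central carbon) give the halide-free neutral allylpalladium tiglate 13, whose allyl faces interconvert by π-σ-π through the CH2 terminus, so that the single bulky chiral monophosphine holds the substituted allyl carbon trans to phosphorus and next to the κ1-carboxylate, and the faster inner-sphere (cis-migration) C–O reductive elimination in non-polar solvent forms the secondary C–O bond and sets the (S) centre under Curtin–Hammett control; the closest known reaction types are the Larock heteroannulation of allenes with 2-iodobenzoic acids (a tethered carboxylate attacks the substituted terminus), three-component aryl iodide/allene/amine couplings, the palladium/MOP formate reduction of allylic esters (the group on palladium goes to the substituted terminus) and the quinone-promoted branched acyloxylation of divalent palladium allyls.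

Step 7
Reactants: 14 MOM-protected (S)-tiglate
Product: 15 (S)-2-(2-hydroxy-3,5-dimethoxy-4-methylphenyl)-6-methylhepta-1,5-dien-3-yl (E)-2-methylbut-2-enoate (target)
Conditions: NaHSO4·SiO2, CH2Cl2 (wet), rt, 1–2 h
Reagents that add atoms: none
Why: Mild heterogeneous Brønsted-acid hydrolysis cleaves the phenolic formaldehyde acetal, which is far more labile than the allylic tiglate, the prenyl alkene or the aryl methyl ethers, so the (S) centre and the (E)-enoate are untouched.

## Compound list
1 | 2,4-dimethoxy-3-methylbenzaldehyde | COc1ccc(C=O)c(OC)c1C | starting material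
2 | 2,4-dimethoxy-3-methylphenyl formate | COc1ccc(OC=O)c(OC)c1C | intermediate
3 | 2,4-dimethoxy-3-methylphenol | COc1ccc(O)c(OC)c1C | intermediate
4 | 1,3-dimethoxy-4-(methoxymethoxy)-2-methylbenzene | COCOc1ccc(OC)c(C)c1OC | intermediate
5 | [3,5-dimethoxy-2-(methoxymethoxy)-4-methylphenyl]lithium | COCOc1c([Li])cc(OC)c(C)c1OC | intermediate
6 | 1-iodo-3,5-dimethoxy-2-(methoxymethoxy)-4-methylbenzene | COCOc1c(I)cc(OC)c(C)c1OC | intermediate
7 | prenyl bromide | CC(C)=CCBr | starting material
8 | ethynylmagnesium bromide | C#C[Mg]Br | starting material
9 | 5-methylhex-4-en-1-yne | C#CCC=C(C)C | intermediate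
10 | N,N-dicyclohexyl-6-methylhept-5-en-2-yn-1-amine | CC(C)=CCC#CCN(C1CCCCC1)C1CCCCC1 | intermediate
11 | 6-methylhepta-1,2,5-triene | C=C=CCC=C(C)C | intermediate
12 | tiglic acid | C/C=C(\C)C(=O)O | starting material
13 | 2-aryl-1-prenyl-allylpalladium tiglate, drawn as the σ-allyl form, phosphine omitted | COCOc1c(cc(OC)c(C)c1OC)C(C[Pd]OC(=O)/C(C)=C/C)=CCC=C(C)C | intermediate
14 | (S)-2-[3,5-dimethoxy-2-(methoxymethoxy)-4-methylphenyl]-6-methylhepta-1,5-dien-3-yl tiglate | C=C(c1cc(OC)c(C)c(OC)c1OCOC)[C@H](CC=C(C)C)OC(=O)/C(C)=C/C | intermediate
15 | (S)-2-(2-hydroxy-3,5-dimethoxy-4-methylphenyl)-6-methylhepta-1,5-dien-3-yl tiglate | C=C(c1cc(OC)c(C)c(OC)c1O)[C@H](CC=C(C)C)OC(=O)/C(C)=C/C | target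

## Step count and risks
Total steps: 7. Longest linear sequence: 5 (steps 1, 2, 3, 6, 7).

**Most likely to fail, first: step 6 (the new step).**
- Outer-sphere attack could give the linear ester.
- Loss of the doubly allylic hydrogen from 13 could give the conjugated triene.
- Zerovalent palladium could re-ionise 14, eroding the ee and the branched ratio.
- The enantioselectivity itself is untested.

**Second: step 7.** The freed phenol sits next to an allylic ester and an acid-sensitive styrene. Acid could therefore trigger closure to a methylene-dihydrobenzofuran and then a benzofuran.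

The fallback changes the protecting-group plan. It sets out from 6 and comes back at 15.
- The MOM group is removed at the robust iodide stage (HCl, MeOH, 50 °C) to give 6-iodo-2,4-dimethoxy-3-methylphenol F1.
- Silylation (TBSCl, imidazole, DMF) gives the TBS ether F2.
- F2 is carried through the coupling of step 6 with 11 and 12 to give the TBS-protected (S)-tiglate F3.
- Buffered fluoride (TBAF/AcOH, THF, 0 °C) gives 15 without any acid.

**Third: step 5.** The skipped enyne can isomerise under hot amine/copper conditions, and both 9 and 11 are volatile.

The fallback sets out from 7, comes back at 11, and bypasses 9 and 10.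
- Bromide 7 is coupled with propargyl alcohol (CuI, K2CO3, NaI, DMF, rt) to give the non-volatile 6-methylhept-5-en-2-yn-1-ol F4.
- Myers allene synthesis (2-nitrobenzenesulfonylhydrazide, PPh3, DEAD, THF, −15 °C to rt) proceeds through the Mitsunobu product, the N-propargylic sulfonylhydrazine F5.
- F5 loses the sulfinic acid to give the propargylic diazene F6, whose retro-ene loss of nitrogen gives 11.

## Further compounds
F1 | step 7 | 6-iodo-2,4-dimethoxy-3-methylphenol | COc1cc(I)c(O)c(OC)c1C
F2 | step 7 | tert-butyl(2-iodo-4,6-dimethoxy-5-methylphenoxy)dimethylsilane | COc1cc(I)c(O[Si](C)(C)C(C)(C)C)c(OC)c1C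
F3 | step 7 | (S)-2-[2-(tert-butyldimethylsilyloxy)-3,5-dimethoxy-4-methylphenyl]-6-methylhepta-1,5-dien-3-yl tiglate | C=C(c1cc(OC)c(C)c(OC)c1O[Si](C)(C)C(C)(C)C)[C@H](CC=C(C)C)OC(=O)/C(C)=C/C
F4 | step 5 | 6-methylhept-5-en-2-yn-1-ol | CC(C)=CCC#CCO
F5 | step 5 | N-(6-methylhept-5-en-2-yn-1-yl)-2-nitrobenzenesulfonohydrazide | CC(C)=CCC#CCN(N)S(=O)(=O)c1ccccc1[N+](=O)[O-]
F6 | step 5 | (6-methylhept-5-en-2-yn-1-yl)diazene | CC(C)=CCC#CCN=N
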